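## Retrosynthetic overview

- The C7 prenyl group is removed first, back to a C7 ketone (B-alkyl Suzuki coupling, exo-face hydroboration, methylenation). That ketone is the handle for the endo prenyl group and also makes C8 an α-carbon.
- Ring B (C1-C8-C7-C6-C5-C9) is then opened at the C1–C8 bond. The plan rests on this bond: it joins two fully substituted carbons that are both α to a carbonyl (C1 to C2 and C9, C8 to C7), so it is made by adding a C8 α-keto radical to the enol carbon C1.
- The monocyclic precursor comes from enantioselective dearomative alkylation of a methyl, prenyl, isobutyryl phloroglucinol at its methyl-bearing carbon with 1,3-dibromo-3-methylbutan-2-one. This sets C5, the stereocentre that controls C1 and C7.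
- The phloroglucinol comes from 2-methylphloroglucinol by Friedel–Crafts isobutyrylation and C-prenylation. Ring A is the original aromatic ring; ring B is formed in step 5.

Key step: step 5

Remark: the enolised tricarbonyl unit of ring A and of its dearomatised precursor is a set of rapidly equilibrating tautomers; every compound is drawn in the tautomer of the target SMILES, CIP descriptors refer to that drawing, and the target numbering (C1 prenyl bridgehead, C2 C=O, C3 isobutyryl, C4 C–OH, C5 methyl bridgehead, C6 CH2, C7, C8 CMe2, C9 bridging C=O) is used for the monocyclic precursors as well.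

## Route

Step 1
Reactants: 1 2-methylbenzene-1,3,5-triol; 2 2-methylpropanoyl chloride
Product: 3 1-(2,4,6-trihydroxy-3-methylphenyl)-2-methylpropan-1-one
Conditions: AlCl3 (4 equiv), PhNO2, 25 → 65 °C; then 1 M HCl, 0 °C
Reagents that add atoms: none
Why: Friedel–Crafts acylation of the electron-rich triol takes one of its two equivalent free ring positions, and the deactivating acyl group should stop a second acylation; no stereocentre is formed.

Step 2
Reactants: 3 1-(2,4,6-trihydroxy-3-methylphenyl)-2-methylpropan-1-one; 4 1-bromo-3-methylbut-2-ene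
Product: 5 2-methyl-1-[2,4,6-trihydroxy-3-methyl-5-(3-methylbut-2-en-1-yl)phenyl]propan-1-one
Conditions: 10% aq. KOH (2 equiv), 4 (1.0 equiv), 0 °C; then 1 M HCl
Reagents that add atoms: none
Why: C-alkylation of the phloroglucinol phenoxide in water should take the only unsubstituted ring carbon, which can rearomatise, in preference to dearomatising attack at the methyl-bearing carbon when one equivalent of bromide is used; no stereocentre is formed.

Step 3
Reactants: 6 3-methylbutan-2-one
Product: 8 1,3-dibromo-3-methylbutan-2-one, via 3-bromo-3-methylbutan-2-one 7 (not isolated)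
Conditions: Br2 (2.05 equiv), PBr3 (cat.), CH2Cl2, −10 → 25 °C; distillation
Reagents that add atoms: bromine, BrBr
Why: Acid-catalysed α-bromination of a ketone goes through the more substituted enol, so the tertiary C3–H is replaced first, and the second bromine can then only enter at the C1 methyl group, the sole remaining enolisable position; no stereocentre is formed.

Step 4
Reactants: 5 2-methyl-1-[2,4,6-trihydroxy-3-methyl-5-(3-methylbut-2-en-1-yl)phenyl]propan-1-one; 8 1,3-dibromo-3-methylbutan-2-one
Product: 9 (6R)-6-(3-bromo-3-methyl-2-oxobutyl)-3,5-dihydroxy-6-methyl-2-(3-methylbut-2-en-1-yl)-4-(2-methylpropanoyl)cyclohexa-2,4-dien-1-one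
Conditions: O-allyl-N-(9-anthracenylmethyl)cinchonidinium bromide (10 mol %), powdered K2CO3 (1.5 equiv), 8 (1.0 equiv), toluene/CHCl3 (7:3), −20 °C; pH 4 phosphate work-up, product kept cold and in the dark
Reagents that add atoms: none
Why: Asymmetric phase-transfer C-alkylation, in which the delocalised phloroglucinol anion, ion-paired with the chiral ammonium cation, attacks the primary α-bromoketone carbon of 8 in an SN2 step (the tertiary bromide cannot react this way) through its less hindered methyl-bearing ring carbon, which dearomatises the ring and should set the quaternary C5 as (R) by shielding of one face of the planar anion; the pseudoenantiomeric cinchoninium salt is the switch if the sense of induction proves to be reversed.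

Step 5
Reactants: 9 (6R)-6-(3-bromo-3-methyl-2-oxobutyl)-3,5-dihydroxy-6-methyl-2-(3-methylbut-2-en-1-yl)-4-(2-methylpropanoyl)cyclohexa-2,4-dien-1-one
Product: 10 (1R,5R)-4-hydroxy-5,8,8-trimethyl-1-(3-methylbut-2-en-1-yl)-3-(2-methylpropanoyl)bicyclo[3.3.1]non-3-ene-2,7,9-trione
Conditions: fac-Ir(ppy)3 (1 mol %), K2HPO4 (2 equiv), degassed MeCN (0.02 M), blue LEDs (450 nm), 25 °C
Reagents that add atoms: none
Why: Proposed new method: photoexcited fac-Ir(ppy)3 (excited trivalent iridium, a strong reductant) passes an electron into the tertiary C8–Br bond of 9, bromide leaves, and the electrophilic tertiary α-keto radical at C8 adds to the electron-rich enol carbon C1; the delocalised radical then centred on C2 is oxidised by tetravalent iridium (or hands its electron to another molecule of 9 in a chain) and loses a proton to give the C2 ketone, with net loss of HBr that the phosphate takes up so that the prenyl group is not exposed to acid. The closest known reaction type is the photoredox or atom-transfer addition of α-bromocarbonyl radicals to enols, silyl enol ethers and enamines to give 1,4-dicarbonyl compounds; new here is its intramolecular use to make a bridged bond between two fully substituted carbons of a dearomatised acylphloroglucinol. Ring B (C1-C8-C7-C6-C5-C9) closes in a 6-exo-trig mode onto the C1=C2 enol double bond. The new stereocentre C1 is set by C5, because the three-atom tether C6-C7-C8 can reach C1 only on the ring face that carries it, which pushes the C1 prenyl group to the other face (1R). The step needs attack at C1 and not at the equally distant C3, and bonding at carbon and not at oxygen: C3 is the acyl-bearing, more hindered carbon whose attack would leave a less delocalised radical, and a carbon radical adds to the enol carbon, not to its oxygen. A radical is chosen because SN2 alkylation at tertiary C8 is not possible and a cation next to the C7 carbonyl is not accessible.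

Step 6
Reactants: 10 (1R,5R)-4-hydroxy-5,8,8-trimethyl-1-(3-methylbut-2-en-1-yl)-3-(2-methylpropanoyl)bicyclo[3.3.1]non-3-ene-2,7,9-trione
Product: 11 (1R,5R)-4-hydroxy-5,8,8-trimethyl-7-methylidene-1-(3-methylbut-2-en-1-yl)-3-(2-methylpropanoyl)bicyclo[3.3.1]non-3-ene-2,9-dione
Conditions: Ph3PCH3Br (5 equiv), KOtBu (4.8 equiv), THF, 0 °C; then 10, 0 → 60 °C; aq. NH4Cl, then 1 M HCl
Reagents that add atoms: methyltriphenylphosphonium bromide, [Br-].C[P+](c1ccccc1)(c1ccccc1)c1ccccc1
Why: Wittig methylenation, in which the first equivalent of ylide deprotonates the acidic enol so that the ring A carbonyls are masked as the enolate, the C9 ketone is buried between two quaternary bridgeheads, and only the C7 ketone should be olefinated; C1 and C5 are quaternary and cannot epimerise.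

Step 7
Reactants: 11 (1R,5R)-4-hydroxy-5,8,8-trimethyl-7-methylidene-1-(3-methylbut-2-en-1-yl)-3-(2-methylpropanoyl)bicyclo[3.3.1]non-3-ene-2,9-dione; 12 1-bromo-2-methylprop-1-ene
Product: 15 (1R,5R,7R)-4-hydroxy-5,8,8-trimethyl-1,7-bis(3-methylbut-2-en-1-yl)-3-(2-methylpropanoyl)bicyclo[3.3.1]non-3-ene-2,9-dione, via ring A boron chelate 13 (not isolated), via C7 borylmethyl chelate 14 (not isolated)
Conditions: 9-BBN dimer (3 equiv of B–H), THF, 0 → 50 °C; then 12 (3 equiv), Pd(dppf)Cl2 (10 mol %), 3 M aq. NaOH, THF/DMF, 50 °C; 1 M HCl work-up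
Reagents that add atoms: 9-borabicyclo[3.3.1]nonane (9-BBN), B1C2CCCC1CCC2 (its atoms other than hydrogen stay only in 13 and 14)
Why: The first equivalent of borane is taken up by the acidic enol as a dialkylboron chelate that masks ring A, then anti-Markovnikov syn hydroboration of the 1,1-disubstituted C7 methylidene (much faster than that of the trisubstituted prenyl alkene) should occur from the exo face of ring B because the endo face is roofed by the C2–C3–C4 bridge, so hydrogen enters C7 exo and the CH2–B arm is left endo (7R), and B-alkyl Suzuki–Miyaura coupling with the alkenyl bromide at zerovalent palladium then completes the prenyl group without touching C7, the aqueous base and acid work-up freeing the enol.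

## Compound list

1 | 2-methylbenzene-1,3,5-triol | Cc1c(O)cc(O)cc1O | starting material
2 | 2-methylpropanoyl chloride | CC(C)C(=O)Cl | starting material
3 | 1-(2,4,6-trihydroxy-3-methylphenyl)-2-methylpropan-1-one | CC(C)C(=O)c1c(O)cc(O)c(C)c1O | intermediate
4 | 1-bromo-3-methylbut-2-ene | CC(C)=CCBr | starting material
5 | 2-methyl-1-[2,4,6-trihydroxy-3-methyl-5-(3-methylbut-2-en-1-yl)phenyl]propan-1-one | CC(C)=CCc1c(O)c(C)c(O)c(C(=O)C(C)C)c1O | intermediate
6 | 3-methylbutan-2-one | CC(C)C(C)=O | starting material
7 | 3-bromo-3-methylbutan-2-one (not isolated) | CC(=O)C(C)(C)Br | intermediate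
8 | 1,3-dibromo-3-methylbutan-2-one | BrCC(=O)C(C)(C)Br | intermediate
9 | (6R)-6-(3-bromo-3-methyl-2-oxobutyl)-3,5-dihydroxy-6-methyl-2-(3-methylbut-2-en-1-yl)-4-(2-methylpropanoyl)cyclohexa-2,4-dien-1-one | CC(C)=CCC1=C(O)C(C(=O)C(C)C)=C(O)[C@@](C)(CC(=O)C(C)(C)Br)C1=O | intermediate
10 | (1R,5R)-4-hydroxy-5,8,8-trimethyl-1-(3-methylbut-2-en-1-yl)-3-(2-methylpropanoyl)bicyclo[3.3.1]non-3-ene-2,7,9-trione | O=C1C[C@@]2(C)C(=O)[C@](CC=C(C)C)(C(=O)C(C(=O)C(C)C)=C2O)C1(C)C | intermediate
11 | (1R,5R)-4-hydroxy-5,8,8-trimethyl-7-methylidene-1-(3-methylbut-2-en-1-yl)-3-(2-methylpropanoyl)bicyclo[3.3.1]non-3-ene-2,9-dione | C=C1C[C@@]2(C)C(=O)[C@](CC=C(C)C)(C(=O)C(C(=O)C(C)C)=C2O)C1(C)C | intermediate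
12 | 1-bromo-2-methylprop-1-ene | CC(C)=CBr | starting material
13 | ring A boron chelate of 11: the C4 enol oxygen and the isobutyryl oxygen bridged by a 9-borabicyclo[3.3.1]nonan-9-yl unit (not isolated) | C=C1C[C@@]2(C)C(=O)[C@](CC=C(C)C)(C(=O)C3=C2O[B-]4(C5CCCC4CCC5)[O+]=C3C(C)C)C1(C)C | intermediate
14 | (7R)-7-endo-[(9-borabicyclo[3.3.1]nonan-9-yl)methyl] derivative of chelate 13 (not isolated) | B1(C2CCCC1CCC2)C[C@@H]3C[C@@]4(C)C(=O)[C@](CC=C(C)C)(C(=O)C5=C4O[B-]6(C7CCCC6CCC7)[O+]=C5C(C)C)C3(C)C | intermediate
15 | (1R,5R,7R)-4-hydroxy-5,8,8-trimethyl-1,7-bis(3-methylbut-2-en-1-yl)-3-(2-methylpropanoyl)bicyclo[3.3.1]non-3-ene-2,9-dione (CNP0265287.1) | CC(C)=CC[C@@H]1C[C@@]2(C)C(=O)[C@](CC=C(C)C)(C(=O)C(C(=O)C(C)C)=C2O)C1(C)C | target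

## Step count and risks

Total step count: 7. Longest linear sequence: 6 steps (steps 1, 2, 4, 5, 6, 7); step 3 is a one-step side branch.

**Step 5 (proposed new method).**
- What may go wrong: the C8 radical may be reduced further and protonated (simple debromination), or the tertiary bromide may lose HBr by elimination, before the slow closure of a bond between two quaternary carbons. The radical addition may also be reversible and unproductive, or occur at C3.
- Fallback (known chemistry): an intramolecular oxidative enolate coupling replaces the radical–enol addition. It sets out from 5, which is alkylated under the conditions of step 4 with commercial 1-bromo-3-methylbutan-2-one (CC(C)C(=O)CBr) in place of 8. This should give the bromine-free ketone (6R)-3,5-dihydroxy-6-methyl-2-(3-methylbut-2-en-1-yl)-6-(3-methyl-2-oxobutyl)-4-(2-methylpropanoyl)cyclohexa-2,4-dien-1-one F1. This ketone is converted with LiHMDS (3.3 equiv, THF, −78 °C) into the trianion (ring enolate plus the C8 ketone enolate) and oxidised with Fe(acac)3 (2.2 equiv, −78 → 0 °C). Only the C8 enolate can couple productively, the C6 enolate having no ring carbon within reach, and the coupling should join C1 and C8. The fallback comes back to the route at 10.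

**Step 4.**
- What may go wrong: alkylation at oxygen or at the prenyl-bearing ring carbon in place of the methyl-bearing carbon, and weak discrimination of the two faces of the anion in the ion pair, giving material of low enantiomeric purity.
- Fallback: resolution replaces asymmetric catalysis. It sets out from 5 and 8, which are combined without chiral catalyst (K2CO3, acetone, 0 °C) to give racemic 6-(3-bromo-3-methyl-2-oxobutyl)-3,5-dihydroxy-6-methyl-2-(3-methylbut-2-en-1-yl)-4-(2-methylpropanoyl)cyclohexa-2,4-dien-1-one F2. Constitutional isomers are removed on silica, and the racemate is separated by preparative chromatography on an amylose tris(3,5-dimethylphenylcarbamate) phase. The (6R) enantiomer is 9, where the fallback comes back to the route, and the (6S)-6-(3-bromo-3-methyl-2-oxobutyl)-3,5-dihydroxy-6-methyl-2-(3-methylbut-2-en-1-yl)-4-(2-methylpropanoyl)cyclohexa-2,4-dien-1-one F3 is set aside.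

**Step 7.**
- What may go wrong: the hindered β-branched alkylborane, held on the concave face, may transmetalate slowly and be lost by protodeboronation or β-hydride elimination. Excess borane may also reduce a ketone.
- Fallback: carbonyl olefination replaces cross-coupling for the last carbon–carbon bond. It sets out from 11, which is hydroborated as in step 7 and then oxidised with NaBO3·4H2O to the alcohol (1R,5R,7R)-4-hydroxy-7-(hydroxymethyl)-5,8,8-trimethyl-1-(3-methylbut-2-en-1-yl)-3-(2-methylpropanoyl)bicyclo[3.3.1]non-3-ene-2,9-dione F4. Parikh–Doering oxidation (SO3·pyridine, DMSO, iPr2NEt, 0 °C) should give the aldehyde (1R,5R,7R)-7-formyl-4-hydroxy-5,8,8-trimethyl-1-(3-methylbut-2-en-1-yl)-3-(2-methylpropanoyl)bicyclo[3.3.1]non-3-ene-2,9-dione F5. This is kept cold to avoid epimerisation at C7 and treated at once with isopropylidenetriphenylphosphorane (from isopropyltriphenylphosphonium iodide and n-BuLi, THF, −78 → 0 °C; one extra equivalent for the enol). The fallback comes back to the route at 15.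

Further compounds
F1 | step 5 | (6R)-3,5-dihydroxy-6-methyl-2-(3-methylbut-2-en-1-yl)-6-(3-methyl-2-oxobutyl)-4-(2-methylpropanoyl)cyclohexa-2,4-dien-1-one | CC(C)=CCC1=C(O)C(C(=O)C(C)C)=C(O)[C@@](C)(CC(=O)C(C)C)C1=O
F2 | step 4 | racemic 6-(3-bromo-3-methyl-2-oxobutyl)-3,5-dihydroxy-6-methyl-2-(3-methylbut-2-en-1-yl)-4-(2-methylpropanoyl)cyclohexa-2,4-dien-1-one | CC(C)=CCC1=C(O)C(C(=O)C(C)C)=C(O)C(C)(CC(=O)C(C)(C)Br)C1=O
F3 | step 4 | (6S)-6-(3-bromo-3-methyl-2-oxobutyl)-3,5-dihydroxy-6-methyl-2-(3-methylbut-2-en-1-yl)-4-(2-methylpropanoyl)cyclohexa-2,4-dien-1-one | CC(C)=CCC1=C(O)C(C(=O)C(C)C)=C(O)[C@](C)(CC(=O)C(C)(C)Br)C1=O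
F4 | step 7 | (1R,5R,7R)-4-hydroxy-7-(hydroxymethyl)-5,8,8-trimethyl-1-(3-methylbut-2-en-1-yl)-3-(2-methylpropanoyl)bicyclo[3.3.1]non-3-ene-2,9-dione | OC[C@@H]1C[C@@]2(C)C(=O)[C@](CC=C(C)C)(C(=O)C(C(=O)C(C)C)=C2O)C1(C)C
F5 | step 7 | (1R,5R,7R)-7-formyl-4-hydroxy-5,8,8-trimethyl-1-(3-methylbut-2-en-1-yl)-3-(2-methylpropanoyl)bicyclo[3.3.1]non-3-ene-2,9-dione | O=C[C@@H]1C[C@@]2(C)C(=O)[C@](CC=C(C)C)(C(=O)C(C(=O)C(C)C)=C2O)C1(C)C
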